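**Retrosynthetic overview**
1. The strategy rests on the γ-ylidene butenolide (ring atoms O, C12, C11, C7, C6, with exocyclic C5=C6). Its four contiguous carbons C6–C7=C11–C12 are those of a cyclobutenone. The ring oxygen is the former C6 hydroxyl, moved in between C6 and C12 while C5 gives up a proton (33 ⇐ 32).
2. Compound 32 is a ten-membered carbocycle C1–C10 with a C1–O–C4 bridge and a fused 4-hydroxycyclobutenone. It is closed at C7–C8 by a Nozaki–Hiyama–Kishi reaction of a C7 vinylogous triflate with a C8 aldehyde on a preformed dihydrofuran.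
3. In the open chain, C5–C6 comes from a β-oxido alkyllithium (reductive opening of a C4–C5 epoxide) and an allyloxycyclobutenedione that already carries C13. C2–C3 comes from acetylide opening of a glycidyl tosylate. The C1≡C2 alkyne is the latent C1 carbonyl.
4. Stereocentres: C10, with the intact C8–C9–C10–C1 chain, comes from (R)-citramalic acid. C4 is set by Sharpless epoxidation of methallyl alcohol. C8 is set in the ring closure. C6 is transient.
5. Order of rings: cyclobutene (bought) → bicyclic C1 ketal → dihydrofuran → ten-membered ring → four-membered ring exchanged for the lactone → C1=C2 enol ether restored in the last step.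

Key step: step 22

Numbering: C1–C10 are the ring carbons, C11/C12/C13 the lactone side (C12 carbonyl, C13 CH2O), C14 the methyl on C10 and C15 the methyl on C4. O4, O6, O8, O10 and O13 are the oxygens on these carbons; O4 ends as the bridge between C4 and C1.
Assumption: the valinol-derived oxazoline–sulfonamide ligand of step 19 is taken to be whichever antipode sends the alkenylchromium to the Re face of the C8 aldehyde.
Remark: C6 is formed without control in step 14, its epimers are interchanged in step 18, and it is erased in step 22. Compounds 24–32 are therefore pairs of C6 epimers, and their SMILES leave C6 open.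

Step 1
Reactants: 1 (R)-citramalic acid
Product: 2 [(4R)-2,2,4-trimethyl-5-oxo-1,3-dioxolan-4-yl]acetic acid
Conditions: Me2C(OMe)2, p-TsOH (cat.), acetone, 23 °C
Reagents that add atoms: 2,2-dimethoxypropane COC(C)(C)OC
Why: Dioxolanone (acetonide) formation engages the tertiary hydroxyl together with the adjacent carboxyl (future C1) in a five-membered ring and leaves only the remote carboxyl (future C8) free, without touching the C10 stereocentre.

Step 2
Reactants: 2 [(4R)-2,2,4-trimethyl-5-oxo-1,3-dioxolan-4-yl]acetic acid
Product: 4 (3R)-3-hydroxy-3-methyloxolan-2-one, via hydroxyethyl dioxolanone 3 (not isolated)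
Conditions: BH3·THF, THF, 0 → 23 °C; MeOH; then p-TsOH (cat.), CH2Cl2, 23 °C
Reagents that add atoms: none
Why: Chemoselective borane reduction of a free carboxylic acid beside the dioxolanone, followed by acid-catalysed translactonisation of the new primary alcohol onto C1 with loss of acetone, gives the five-membered lactone in which C1 (acyl) and C8 (alkoxy) are told apart.

Step 3
Reactants: 4 (3R)-3-hydroxy-3-methyloxolan-2-one
Product: 5 (3R)-3-methyl-3-(triethylsilyloxy)oxolan-2-one
Conditions: TESOTf, 2,6-lutidine, CH2Cl2, 0 °C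
Reagents that add atoms: triethylsilyl triflate CC[Si](CC)(CC)OS(=O)(=O)C(F)(F)F
Why: Silylation of a hindered tertiary alcohol by a silyl triflate and a non-nucleophilic base installs the O10 triethylsilyl ether that later shields the C10 carbinol from lead.

Step 4
Reactants: 5 (3R)-3-methyl-3-(triethylsilyloxy)oxolan-2-one
Product: 6 (3R)-3-methyl-3-(triethylsilyloxy)oxolan-2-ol (lactol; both anomers)
Conditions: i-Bu2AlH, CH2Cl2, −78 °C; Rochelle salt
Reagents that add atoms: none
Why: Partial reduction of a lactone by i-Bu2AlH at low temperature stops at the tetrahedral aluminium alkoxide, which gives the lactol on work-up.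

Step 5
Reactants: 6 (3R)-3-methyl-3-(triethylsilyloxy)oxolan-2-ol
Product: 7 (3R)-3-methyl-3-(triethylsilyloxy)pent-4-yn-1-ol
Conditions: dimethyl (1-diazo-2-oxopropyl)phosphonate, K2CO3, MeOH, 23 °C
Reagents that add atoms: Ohira–Bestmann reagent COP(=O)(OC)C(=[N+]=[N-])C(C)=O
Why: Ohira–Bestmann (Seyferth–Gilbert) homologation acts on the open hydroxy aldehyde form of the lactol, adds C2 and turns C1 into an alkyne carbon, the quaternary C10 having no proton to lose; a base-induced shift of the silyl group from O10 to O8 would be harmless because step 6 silylates whichever hydroxyl is free.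

Step 6
Reactants: 7 (3R)-3-methyl-3-(triethylsilyloxy)pent-4-yn-1-ol
Product: 8 (3R)-3-methyl-1,3-bis(triethylsilyloxy)pent-4-yne (C8–C9–C10–C1≡C2)
Conditions: TESOTf, 2,6-lutidine, CH2Cl2, 0 °C
Reagents that add atoms: triethylsilyl triflate CC[Si](CC)(CC)OS(=O)(=O)C(F)(F)F
Why: Silylation with the triflate covers a primary or a tertiary hydroxyl alike, so that the single bis-silyl ether results, its primary O8 ether being the one that can later be oxidised directly.

Step 7
Reactants: 9 2-methylprop-2-en-1-ol (methallyl alcohol)
Product: 11 [(2S)-2-methyloxiran-2-yl]methyl 4-toluenesulfonate, via (R)-2-methylglycidol 10 (not isolated)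
Conditions: Ti(OiPr)4 (cat.), D-(−)-diisopropyl tartrate (cat.), cumene hydroperoxide, 3 Å sieves, CH2Cl2, −20 °C; then TsCl, Et3N, 4-(dimethylamino)pyridine (cat.), −10 °C
Reagents that add atoms: cumene hydroperoxide CC(C)(OO)c1ccccc1; 4-toluenesulfonyl chloride Cc1ccc(cc1)S(Cl)(=O)=O
Why: Sharpless asymmetric epoxidation with the D-(−)-tartrate delivers oxygen to the face of the 1,1-disubstituted allylic alcohol that gives the (R)-epoxy alcohol and thereby sets C4, and sulfonylation in the same flask avoids isolation of the water-soluble glycidol.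

Step 8
Reactants: 8 (3R)-3-methyl-1,3-bis(triethylsilyloxy)pent-4-yne; 11 [(2S)-2-methyloxiran-2-yl]methyl 4-toluenesulfonate
Product: 13 (2S,6R)-2-hydroxy-2,6-dimethyl-6,8-bis(triethylsilyloxy)oct-4-yn-1-yl 4-toluenesulfonate, via lithium acetylide 12 (not isolated)
Conditions: n-BuLi, THF, −78 °C; BF3·OEt2; then 11, −78 °C
Reagents that add atoms: n-butyllithium [Li]CCCC (lithium of 12 only)
Why: BF3-assisted opening of an epoxide by a lithium acetylide takes place at the unsubstituted carbon (C3), forms C2–C3, leaves the neopentyl-type tosylate alone and breaks no bond at C4, whose configuration is therefore kept.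

Step 9
Reactants: 13 (2S,6R)-2-hydroxy-2,6-dimethyl-6,8-bis(triethylsilyloxy)oct-4-yn-1-yl 4-toluenesulfonate
Product: 14 (2S)-2-methyl-2-[(4R)-4-methyl-4,6-bis(triethylsilyloxy)hex-2-yn-1-yl]oxirane (C4–C5 epoxide)
Conditions: NaH, THF, 0 °C
Reagents that add atoms: none
Why: Intramolecular Williamson displacement of the tosylate by the C4 alkoxide moves the epoxide to C4–C5 with the C4–O bond intact, which places the future carbanion site at the primary carbon C5.

Step 10
Reactants: 15 squaric acid
Product: 16 3,4-bis(allyloxy)cyclobut-3-ene-1,2-dione (diallyl squarate)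
Conditions: allyl alcohol, PhMe, reflux, Dean–Stark trap
Reagents that add atoms: allyl alcohol C=CCO
Why: Azeotropic esterification of the vinylogous diacid gives the diallyl ester, allyl being chosen in place of a simple alkyl group because it can later be taken off O7 under neutral conditions.

Step 11
Reactants: 17 (tributylstannyl)methanol
Product: 18 tributyl[(1-ethoxyethoxy)methyl]stannane
Conditions: ethyl vinyl ether, pyridinium 4-toluenesulfonate (cat.), CH2Cl2, 23 °C
Reagents that add atoms: ethyl vinyl ether C=COCC
Why: Acid-catalysed addition of the alcohol to the vinyl ether gives a mixed acetal, an oxygen protecting group that cannot migrate to carbon after lithiation as a silyl group would (retro-Brook shift).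

Step 12
Reactants: 18 tributyl[(1-ethoxyethoxy)methyl]stannane; 16 diallyl squarate
Product: 21 3-(allyloxy)-4-(hydroxymethyl)cyclobut-3-ene-1,2-dione, via alkoxymethyllithium 19 (not isolated), via squarate adduct 20 (not isolated)
Conditions: n-BuLi, THF, −78 °C; 16, −78 °C; aq NH4Cl; then 12 M HCl (cat.), THF–H2O, 23 °C
Reagents that add atoms: n-butyllithium [Li]CCCC (lithium of 19 only)
Why: Tin–lithium exchange gives the alkoxymethyllithium, which adds 1,2 to one carbonyl of the squarate, and aqueous acid then ionises the tertiary carbinol, hydrolyses the allyloxy-stabilised cation to the cyclobutenedione with loss of one allyl alcohol and cleaves the acetal (standard mono-substitution of a squarate ester).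

Step 13
Reactants: 21 3-(allyloxy)-4-(hydroxymethyl)cyclobut-3-ene-1,2-dione
Product: 22 3-(allyloxy)-4-[(tert-butyldimethylsilyloxy)methyl]cyclobut-3-ene-1,2-dione
Conditions: TBSOTf, 2,6-lutidine, CH2Cl2, −78 °C
Reagents that add atoms: tert-butyldimethylsilyl triflate CC(C)(C)[Si](C)(C)OS(=O)(=O)C(F)(F)F
Why: Silylation with the triflate and a hindered pyridine avoids nucleophilic amines, which would attack the vinylogous ester, and installs the O13 silyl ether.

Step 14
Reactants: 14 C4–C5 epoxide; 22 3-(allyloxy)-4-[(tert-butyldimethylsilyloxy)methyl]cyclobut-3-ene-1,2-dione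
Product: 24 3-(allyloxy)-2-[(tert-butyldimethylsilyloxy)methyl]-4-hydroxy-4-[(2S,6R)-2-hydroxy-2,6-dimethyl-6,8-bis(triethylsilyloxy)oct-4-yn-1-yl]cyclobut-2-en-1-one (both C6 epimers), via β-oxido alkyllithium 23 (not isolated)
Conditions: lithium 4,4′-di-tert-butylbiphenylide (2.2 equiv), THF, −78 °C; then 22, −78 °C; aq NH4Cl
Reagents that add atoms: lithium (as its 4,4′-di-tert-butylbiphenyl radical anion) [Li] (lithium of 23 only)
Why: Reductive opening of the 2,2-disubstituted epoxide by the arene radical anion gives the primary carbanion next to a lithium alkoxide, which does not eliminate at −78 °C because the leaving group would be lithium oxide and which adds 1,2 to the carbonyl flanked by the allyloxy carbon (the other carbonyl is deactivated as a vinylogous ester), forming C5–C6; the dialkyl alkyne and the silyl ethers are outside the reach of the reductant at this temperature and C6 is formed without control.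

Step 15
Reactants: 24 open-chain 4-hydroxycyclobutenone diol
Product: 25 bicyclic C1 ketal (6,8-dioxabicyclo[3.2.1]octane with bridgeheads C1 and C4; O4 and O6 on C1; spiro at C6 to the allyloxycyclobutenone; 1R,4S,10R)
Conditions: (Ph3P)AuCl (2 mol %), AgOTf (2 mol %), 4 Å sieves, CH2Cl2, 0 → 23 °C
Reagents that add atoms: none
Why: Gold-catalysed double hydroalkoxylation of an alkynediol, in which the C4 hydroxyl adds 5-endo-dig to C1 and the C6 hydroxyl traps the derived oxocarbenium ion in a six-membered ring, gives the bicyclic ketal whose C1 configuration is dictated by C4 (both bridges on one face) and in which C1 and O6 protect each other.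

Step 16
Reactants: 25 bicyclic C1 ketal
Product: 26 2,3-dihydrofuran (C1=C2; O6 trimethylsilyl ether; O8 and O10 triethylsilyl ethers; C7 allyloxy)
Conditions: TMSOTf, i-Pr2NEt, CH2Cl2, −20 → 0 °C
Reagents that add atoms: trimethylsilyl triflate C[Si](C)(C)OS(=O)(=O)C(F)(F)F
Why: In this silyl triflate–amine conversion of a ketal into an enol ether the C1–O6 bond ionises (O4 is the better donor, the cyclobutenyl oxygen the better leaving group, and a five-membered oxocarbenium ion results), the amine removes a C2 proton since C10 has none, and O6 emerges as its trimethylsilyl ether, so that the two tertiary hydroxyls are told apart without a selective protection.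

Step 17
Reactants: 26 dihydrofuran with O8 triethylsilyl ether
Product: 27 C8 aldehyde (dihydrofuran; O6 trimethylsilyl; C7 allyloxy)
Conditions: (COCl)2, DMSO, CH2Cl2, −78 → −40 °C; Et3N, −78 → 0 °C
Reagents that add atoms: none
Why: Under Swern conditions a primary triethylsilyl ether is attacked by the chlorosulfonium ion and oxidised directly to the aldehyde, whereas the tertiary silyl ethers and the tert-butyldimethylsilyl ether are inert and the enol ether survives the cold, finally basic medium.

Step 18
Reactants: 27 C8 aldehyde with C7 allyloxy group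
Product: 29 C7 vinylogous triflate C8 aldehyde, via stannyl vinylogous ester 28 (not isolated)
Conditions: Pd(PPh3)4 (3 mol %), Bu3SnH, CH2Cl2, 0 °C; then 2,6-di-tert-butylpyridine, Tf2O, −78 °C; used at once
Reagents that add atoms: triflic anhydride O=S(=O)(OS(=O)(=O)C(F)(F)F)C(F)(F)F; tributyltin hydride CCCC[SnH](CCCC)CCCC (tin of 28 only)
Why: Zerovalent palladium ionises the allyl vinylogous ester, tributyltin hydride reduces the π-allyl complex to propene faster than the ambident anion can be re-allylated at C11, and the neutral stannyl ester is sulfonylated at −78 °C before the enol ether or the aldehyde can react; because the O–C7–C11–C12–O unit is symmetric about the C6···C11 axis, sulfonylation at either oxygen gives the same constitution and only exchanges the C6 epimers (allyl ester cleavage followed by enol triflate formation from a cyclic 1,3-dione).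

Step 19
Reactants: 29 C7 vinylogous triflate C8 aldehyde
Product: 30 macrocyclic (8S)-carbinol (ten-membered ring C1–C10; C1=C2 dihydrofuran bridge; fused cyclobutenone; O6 trimethylsilyl)
Conditions: CrCl2, N-[2-(4-isopropyl-4,5-dihydro-1,3-oxazol-2-yl)-6-methylphenyl]methanesulfonamide (the enantiomer that delivers the (8S)-carbinol), Et3N, NiCl2 (cat.), THF–DMF, slow addition to 2 mM, 23 °C; aq sodium serinate, pH 8
Reagents that add atoms: none
Why: In this Nozaki–Hiyama–Kishi reaction zerovalent nickel inserts into the C7–O triflate bond and transmetallation gives a trivalent alkenylchromium species that tolerates ketone, enol ether and silyl ethers and adds only to the aldehyde; the dihydrofuran holds the C10 and C5 arms on one side as in known closures of oxygen-bridged ten-membered carbocycles, and C8 (S) is set by the chiral sulfonamide ligand on chromium, which directs C7 to the Re face of the aldehyde.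

Step 20
Reactants: 30 macrocyclic (8S)-carbinol
Product: 31 O8 tert-butyldimethylsilyl ether of 30
Conditions: TBSOTf, 2,6-lutidine, CH2Cl2, −78 °C
Reagents that add atoms: tert-butyldimethylsilyl triflate CC(C)(C)[Si](C)(C)OS(=O)(=O)C(F)(F)F
Why: Silyl triflate protection of the hindered secondary allylic alcohol under basic conditions is done at once, because a free O8 hydroxyl could add across the C1=C2 enol ether in a five-membered ring.

Step 21
Reactants: 31 O8 tert-butyldimethylsilyl ether
Product: 32 macrocyclic 4-hydroxycyclobutenone (C1 methyl ketal 1R; O10 triethylsilyl; O8 and O13 tert-butyldimethylsilyl; free C6 hydroxyl; both C6 epimers)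
Conditions: pyridinium 4-toluenesulfonate (cat.), MeOH–CH2Cl2, 0 °C
Reagents that add atoms: methanol CO
Why: Acid-catalysed addition of methanol to the enol ether goes through the bridgehead oxocarbenium ion, which methanol can reach only from the outer face so that C10 and C5 stay cis on the oxolane, while the labile O6 trimethylsilyl ether is methanolysed in the same operation and the freed hydroxyl cannot reach C1 because the C10–C1–O–C6 array would have to be anti within a seven-membered ring.

Step 22
Reactants: 32 macrocyclic 4-hydroxycyclobutenone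
Product: 33 ylidene butenolide tricycle (5E; C1 methyl ketal; O10 triethylsilyl; O8 and O13 tert-butyldimethylsilyl)
Conditions: Pb(OAc)4 (2 equiv), pyridine, PhMe, 0 → 23 °C
Reagents that add atoms: none
Why: Ligand exchange gives the tetravalent-lead alkoxide of the C6 hydroxyl, whose homolysis leaves an alkoxyl radical that undergoes strain-driven β-scission of C6–C12 to a C6 ketone and a ketene-like C12 acyl radical; this radical (or the acylium ion formed from it by one-electron oxidation) is captured by the C6 carbonyl oxygen, the ring radical is oxidised to the C6 oxocarbenium ion, and base removes a C5 proton to give C5=C6. The closest known reaction type is the Pb(OAc)4 ring expansion of squarate-derived 4-alkyl-4-hydroxycyclobutenones to 5-alkylidene- and 5-acetoxy-2(5H)-furanones. The five-membered lactone closes 5-endo-trig with respect to the C6=O bond, both atoms of which end in the ring (seen from an acylium ion the same closure is exo at C12), and it is feasible because C6=O and C12 are held cis on C7=C11. No stereocentre is formed and the C6 epimers converge, while the C5=C6 geometry (C4 cis to C7, E) is imposed by the bridged ten-membered ring, which would be far more strained with C4 turned away from C8. The step needs cleavage of C6–C12 and not of C6–C7 or C6–C5, which is secured by acyl over vinyl or primary alkyl radical stability together with relief of ring strain, and it needs lead to meet only one hydroxyl and no electron-rich alkene, which is secured by the C1 methyl ketal and the silyl ethers at O8, O10 and O13. Capture of the cation by acetate would not be a dead end, since loss of acetic acid under the pyridine buffer drains to the same product.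

Step 23
Reactants: 33 ylidene butenolide tricycle
Product: 34 8,10,13-triol C1 methyl ketal
Conditions: Bu4NF–AcOH (1:1), THF, 0 → 23 °C
Reagents that add atoms: none
Why: Buffered fluoride desilylation removes all three silyl groups without acid, which matters because a free O8 hydroxyl and an acid-activated C1 ketal would form a spiroketal, and the enol ester of the lactone is out of reach of O8, which stands trans to C12 on C7=C11.

Step 24
Reactants: 34 8,10,13-triol C1 methyl ketal
Product: 35 13-acetate 8,10-diol C1 methyl ketal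
Conditions: AcCl, 2,4,6-collidine, CH2Cl2, −78 °C
Reagents that add atoms: acetyl chloride CC(Cl)=O
Why: Kinetically selective acylation with acetyl chloride and collidine at −78 °C esterifies the unhindered primary allylic hydroxyl far faster than the secondary O8 and the tertiary O10 hydroxyl.

Step 25
Reactants: 35 13-acetate 8,10-diol C1 methyl ketal
Product: 36 8-methacrylate 13-acetate C1 methyl ketal (free C10 hydroxyl)
Conditions: methacrylic anhydride, Et3N, 4-(dimethylamino)pyridine (cat.), CH2Cl2, 0 → 23 °C
Reagents that add atoms: methacrylic anhydride C=C(C)C(=O)OC(=O)C(C)=C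
Why: Nucleophile-catalysed acylation with the anhydride esterifies the secondary alcohol with retention at C8 and leaves the tertiary C10 hydroxyl untouched.

Step 26
Reactants: 36 8-methacrylate 13-acetate C1 methyl ketal
Product: 38 CNP0394509.2 (target), via O10-trimethylsilyl enol ether 37 (not isolated)
Conditions: TMSOTf (3 equiv), i-Pr2NEt, CH2Cl2, −20 → 0 °C; aq NaHCO3; crude, Bu4NF–AcOH (1:1), THF, 0 °C
Reagents that add atoms: trimethylsilyl triflate C[Si](C)(C)OS(=O)(=O)C(F)(F)F (silicon of 37 only)
Why: The same silyl triflate–amine elimination as in step 16 first silylates O10, then ionises the C1–OMe bond and removes a C2 proton (C10 has none, so only C1=C2 can form), and the tertiary trimethylsilyl ether is so labile that brief buffered fluoride frees the C10 hydroxyl without harm to the enol ether, the esters or the ylidene lactone; no free O8 hydroxyl ever coexists with the enol ether.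

**Compound list**
1 | (R)-citramalic acid | C[C@@](O)(CC(O)=O)C(O)=O | starting material
2 | [(4R)-2,2,4-trimethyl-5-oxo-1,3-dioxolan-4-yl]acetic acid | C[C@]1(CC(O)=O)OC(C)(C)OC1=O | intermediate
3 | (5R)-5-(2-hydroxyethyl)-2,2,5-trimethyl-1,3-dioxolan-4-one (not isolated) | C[C@]1(CCO)OC(C)(C)OC1=O | intermediate
4 | (3R)-3-hydroxy-3-methyloxolan-2-one | C[C@@]1(O)CCOC1=O | intermediate
5 | (3R)-3-methyl-3-(triethylsilyloxy)oxolan-2-one | C[C@@]1(O[Si](CC)(CC)CC)CCOC1=O | intermediate
6 | (3R)-3-methyl-3-(triethylsilyloxy)oxolan-2-ol, both anomers | C[C@@]1(O[Si](CC)(CC)CC)CCOC1O | intermediate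
7 | (3R)-3-methyl-3-(triethylsilyloxy)pent-4-yn-1-ol | C#C[C@](C)(O[Si](CC)(CC)CC)CCO | intermediate
8 | (3R)-3-methyl-1,3-bis(triethylsilyloxy)pent-4-yne | C#C[C@](C)(O[Si](CC)(CC)CC)CCO[Si](CC)(CC)CC | intermediate
9 | 2-methylprop-2-en-1-ol | C=C(C)CO | starting material
10 | (R)-2-methylglycidol (not isolated) | C[C@@]1(CO)CO1 | intermediate
11 | [(2S)-2-methyloxiran-2-yl]methyl 4-toluenesulfonate | C[C@@]1(COS(=O)(=O)c2ccc(C)cc2)CO1 | intermediate
12 | lithium acetylide of 8 (not isolated) | [Li]C#C[C@](C)(O[Si](CC)(CC)CC)CCO[Si](CC)(CC)CC | intermediate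
13 | (2S,6R)-2-hydroxy-2,6-dimethyl-6,8-bis(triethylsilyloxy)oct-4-yn-1-yl 4-toluenesulfonate (4S,10R) | CC[Si](CC)(CC)OCC[C@@](C)(O[Si](CC)(CC)CC)C#CC[C@](C)(O)COS(=O)(=O)c1ccc(C)cc1 | intermediate
14 | (2S)-2-methyl-2-[(4R)-4-methyl-4,6-bis(triethylsilyloxy)hex-2-yn-1-yl]oxirane (4S,10R) | CC[Si](CC)(CC)OCC[C@@](C)(O[Si](CC)(CC)CC)C#CC[C@@]1(C)CO1 | intermediate
15 | squaric acid | OC1=C(O)C(=O)C1=O | starting material
16 | 3,4-bis(allyloxy)cyclobut-3-ene-1,2-dione | C=CCOC1=C(OCC=C)C(=O)C1=O | intermediate
17 | (tributylstannyl)methanol | CCCC[Sn](CCCC)(CCCC)CO | starting material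
18 | tributyl[(1-ethoxyethoxy)methyl]stannane | CCCC[Sn](CCCC)(CCCC)COC(C)OCC | intermediate
19 | (1-ethoxyethoxy)methyllithium (not isolated) | [Li]COC(C)OCC | intermediate
20 | 2,3-bis(allyloxy)-4-[(1-ethoxyethoxy)methyl]-4-hydroxycyclobut-2-en-1-one (not isolated) | C=CCOC1=C(OCC=C)C(O)(COC(C)OCC)C1=O | intermediate
21 | 3-(allyloxy)-4-(hydroxymethyl)cyclobut-3-ene-1,2-dione | C=CCOC1=C(CO)C(=O)C1=O | intermediate
22 | 3-(allyloxy)-4-[(tert-butyldimethylsilyloxy)methyl]cyclobut-3-ene-1,2-dione | C=CCOC1=C(CO[Si](C)(C)C(C)(C)C)C(=O)C1=O | intermediate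
23 | C5-lithio C4-lithium alkoxide from 14 (not isolated) | [Li]C[C@@](C)(O[Li])CC#C[C@](C)(O[Si](CC)(CC)CC)CCO[Si](CC)(CC)CC | intermediate
24 | open-chain 4-hydroxycyclobutenone, C4 and C6 diol, C1≡C2 alkyne (4S,10R; both C6 epimers) | C=CCOC1=C(CO[Si](C)(C)C(C)(C)C)C(=O)C1(O)C[C@@](C)(O)CC#C[C@](C)(O[Si](CC)(CC)CC)CCO[Si](CC)(CC)CC | intermediate
25 | bicyclic C1 ketal with O4 and O6, spiro cyclobutenone at C6 (1R,4S,10R; both C6 epimers) | CC[Si](CC)(CC)OCC[C@@](C)(O[Si](CC)(CC)CC)[C@@]12CC[C@@](C)(CC3(O1)C(=O)C(CO[Si](C)(C)C(C)(C)C)=C3OCC=C)O2 | intermediate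
26 | C1=C2 dihydrofuran, O6-TMS, O8-TES, O10-TES, O13-TBS, C7 allyloxy (4S,10R) | CC[Si](CC)(CC)OCC[C@@](C)(O[Si](CC)(CC)CC)C1=CC[C@@](C)(CC2(O[Si](C)(C)C)C(=O)C(CO[Si](C)(C)C(C)(C)C)=C2OCC=C)O1 | intermediate
27 | C8 aldehyde of 26 | O=CC[C@@](C)(O[Si](CC)(CC)CC)C1=CC[C@@](C)(CC2(O[Si](C)(C)C)C(=O)C(CO[Si](C)(C)C(C)(C)C)=C2OCC=C)O1 | intermediate
28 | tributylstannyl vinylogous ester at O7 (not isolated) | O=CC[C@@](C)(O[Si](CC)(CC)CC)C1=CC[C@@](C)(CC2(O[Si](C)(C)C)C(=O)C(CO[Si](C)(C)C(C)(C)C)=C2O[Sn](CCCC)(CCCC)CCCC)O1 | intermediate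
29 | C7 vinylogous triflate, C8 aldehyde | O=CC[C@@](C)(O[Si](CC)(CC)CC)C1=CC[C@@](C)(CC2(O[Si](C)(C)C)C(=O)C(CO[Si](C)(C)C(C)(C)C)=C2OS(=O)(=O)C(F)(F)F)O1 | intermediate
30 | macrocyclic carbinol (4S,8S,10R), C1=C2 enol ether, O6-TMS | O[C@H]1C[C@@](C)(O[Si](CC)(CC)CC)C2=CC[C@@](C)(CC3(O[Si](C)(C)C)C(=O)C(CO[Si](C)(C)C(C)(C)C)=C13)O2 | intermediate
31 | O8-TBS ether of 30 | CC(C)(C)[Si](C)(C)O[C@H]1C[C@@](C)(O[Si](CC)(CC)CC)C2=CC[C@@](C)(CC3(O[Si](C)(C)C)C(=O)C(CO[Si](C)(C)C(C)(C)C)=C13)O2 | intermediate
32 | macrocyclic 4-hydroxycyclobutenone, C1 methyl ketal (1R,4S,8S,10R; both C6 epimers) | CC(C)(C)[Si](C)(C)O[C@H]1C[C@@](C)(O[Si](CC)(CC)CC)[C@@]2(OC)CC[C@@](C)(CC3(O)C(=O)C(CO[Si](C)(C)C(C)(C)C)=C13)O2 | intermediate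
33 | ylidene butenolide tricycle, C1 methyl ketal (1R,4S,5E,8S,10R) | CC(C)(C)[Si](C)(C)O[C@H]1C[C@@](C)(O[Si](CC)(CC)CC)[C@@]2(OC)CC[C@@](C)(/C=C3/OC(=O)C(CO[Si](C)(C)C(C)(C)C)=C31)O2 | intermediate
34 | 8,10,13-triol C1 methyl ketal | O[C@H]1C[C@@](C)(O)[C@@]2(OC)CC[C@@](C)(/C=C3/OC(=O)C(CO)=C31)O2 | intermediate
35 | 13-acetate 8,10-diol C1 methyl ketal | O[C@H]1C[C@@](C)(O)[C@@]2(OC)CC[C@@](C)(/C=C3/OC(=O)C(COC(C)=O)=C31)O2 | intermediate
36 | 8-methacrylate 13-acetate C1 methyl ketal | C=C(C)C(=O)O[C@H]1C[C@@](C)(O)[C@@]2(OC)CC[C@@](C)(/C=C3/OC(=O)C(COC(C)=O)=C31)O2 | intermediate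
37 | O10-TMS ether of the target (not isolated) | C=C(C)C(=O)O[C@H]1C[C@@](C)(O[Si](C)(C)C)C2=CC[C@@](C)(/C=C3/OC(=O)C(COC(C)=O)=C31)O2 | intermediate
38 | CNP0394509.2 (4S,5E,8S,10R) | C=C(C)C(=O)O[C@H]1C[C@@](C)(O)C2=CC[C@@](C)(/C=C3/OC(=O)C(COC(C)=O)=C31)O2 | target

**Step count**
Total steps: 26. Longest linear sequence: 21 (steps 1–6, 8, 9, 14–26).

**Steps most likely to fail**

1. Step 22. The cation may be captured by acetate without the following elimination. The alkoxyl radical may fragment toward C5. The acetic acid released may strip the ketal and expose the enol ether to lead. In this fallback the oxygen is inserted thermally and the oxidation level is adjusted afterwards. It sets out from 32. Heating in toluene or xylene (110–140 °C) opens the cyclobutenone to the hydroxy vinylketene, whose hydroxyl adds to the ketene carbon to give the C6–H butenolide F1. LiN(SiMe3)2 and TBSCl in THF at −78 °C give the 2-silyloxyfuran F2. N-bromosuccinimide at −78 °C brominates C6 to the C6-bromobutenolide F3. DBU then removes hydrogen bromide across C5–C6, and the route is rejoined at 33.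

2. Step 19. Ring closure may be slower than reduction or hydrolysis of the triflate. The ligand may also fail to override the bias of the two C6-epimeric substrates, which would give poor facial selectivity at C8. In this fallback C8 is set by reduction instead of C–C bond formation. It sets out from 29. The ring is closed with ligand-free CrCl2/NiCl2 in DMF, which gives 30 together with its 8R epimer F4. Dess–Martin periodinane buffered with NaHCO3 converts the mixture into the C8 ketone F5. Corey–Bakshi–Shibata reduction follows, with (R)-1-methyl-3,3-diphenyltetrahydro-1H,3H-pyrrolo[1,2-c][1,3,2]oxazaborole and catecholborane at −78 °C. C7 acts as the large alkenyl group, and C12 is shielded by the fully substituted C6 and C11. Hydride is delivered to give the 8S alcohol, and the route is rejoined at 30.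

3. Step 18. Triflic anhydride or adventitious acid may attack the enol ether, the aldehyde may be sulfonylated at its enol, or the vinylogous triflate may be lost on handling. In this fallback the triflate is installed earlier, on the robust bicyclic ketal, where neither enol ether nor aldehyde exists yet. It sets out from 25. Pd(PPh3)4 and Bu3SnH give the stannyl ester on the bicyclic ketal F6, and Tf2O gives the bicyclic ketal triflate F7. TMSOTf and i-Pr2NEt open the ketal to the dihydrofuran triflate F8 (O6-TMS, O8-TES). Swern oxidation of its primary triethylsilyl ether rejoins the route at 29.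

**Further compounds**
F1 | step 22 | C6–H butenolide, C1 methyl ketal, O10-TES, O8,O13-bis-TBS (C6 open) | CC(C)(C)[Si](C)(C)O[C@H]1C[C@@](C)(O[Si](CC)(CC)CC)[C@@]2(OC)CC[C@@](C)(CC3OC(=O)C(CO[Si](C)(C)C(C)(C)C)=C31)O2
F2 | step 22 | 2-(tert-butyldimethylsilyloxy)furan from F1 | CC(C)(C)[Si](C)(C)O[C@H]1C[C@@](C)(O[Si](CC)(CC)CC)[C@@]2(OC)CC[C@@](C)(Cc3oc(O[Si](C)(C)C(C)(C)C)c(CO[Si](C)(C)C(C)(C)C)c31)O2
F3 | step 22 | C6-bromobutenolide (C6 open) | CC(C)(C)[Si](C)(C)O[C@H]1C[C@@](C)(O[Si](CC)(CC)CC)[C@@]2(OC)CC[C@@](C)(CC3(Br)OC(=O)C(CO[Si](C)(C)C(C)(C)C)=C31)O2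
F4 | step 19 | 8R epimer of 30 | O[C@@H]1C[C@@](C)(O[Si](CC)(CC)CC)C2=CC[C@@](C)(CC3(O[Si](C)(C)C)C(=O)C(CO[Si](C)(C)C(C)(C)C)=C13)O2
F5 | step 19 | macrocyclic C8 ketone | O=C1C[C@@](C)(O[Si](CC)(CC)CC)C2=CC[C@@](C)(CC3(O[Si](C)(C)C)C(=O)C(CO[Si](C)(C)C(C)(C)C)=C13)O2
F6 | step 18 | tributylstannyl vinylogous ester on the bicyclic ketal | CC[Si](CC)(CC)OCC[C@@](C)(O[Si](CC)(CC)CC)[C@@]12CC[C@@](C)(CC3(O1)C(=O)C(CO[Si](C)(C)C(C)(C)C)=C3O[Sn](CCCC)(CCCC)CCCC)O2
F7 | step 18 | C7 vinylogous triflate on the bicyclic ketal | CC[Si](CC)(CC)OCC[C@@](C)(O[Si](CC)(CC)CC)[C@@]12CC[C@@](C)(CC3(O1)C(=O)C(CO[Si](C)(C)C(C)(C)C)=C3OS(=O)(=O)C(F)(F)F)O2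
F8 | step 18 | dihydrofuran C7 triflate, O6-TMS, O8-TES | CC[Si](CC)(CC)OCC[C@@](C)(O[Si](CC)(CC)CC)C1=CC[C@@](C)(CC2(O[Si](C)(C)C)C(=O)C(CO[Si](C)(C)C(C)(C)C)=C2OS(=O)(=O)C(F)(F)F)O1
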